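**Retrosynthetic overview**

1. Numbering (cembrane): ring C1–C14; C1 carries C15H(C17H3)–C16(=O)–O, and this oxygen sits on C3; C4 = C(CH3)(OH); C7 = CH(OH); C8 = C(=C19H2); C11–C12 = oxirane with the C20 methyl on C12.
2. Target 26 ⇐ desilylation and late Shi epoxidation (oxirane, formed last) ⇐ 14-membered carbocycle closed at C7–C8 by a CrCl2/NiCl2-mediated alkenyl bromide–aldehyde coupling (second ring) ⇐ C12–C13 by B-alkyl Suzuki coupling of vinyl lactone 13 with bromo-iodo-diene 20.
3. Lactone 13 ⇐ key step: Ireland–Claisen rearrangement of the acyclic bis-epoxy (E)-allylic propanoate 7 and, in the same flask, opening of the C3–C4 oxirane by the new carboxylate. This forms C15–C1 and O–C3 and closes the oxan-2-one ring (first ring).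
4. Enabling feature: in the six-membered lactone O–C16(=O)–C15–C1–C2–C3, the C15–C1 bond is the α,β bond of an acid whose γ,δ positions are C14 and C13 (retron of a γ,δ-unsaturated acid), and O–C3 is anti to the tertiary C4 hydroxyl (signature of a carboxylate-opened (3S,4S)-oxirane of an E trisubstituted alkene).
5. Ester 7 ⇐ geranyl bromide + (2R)-but-3-yn-2-ol + propanoic anhydride (alkynylation, trans-reduction, acylation, double Shi epoxidation); the terminal oxirane masks the C7 aldehyde.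

Key step: step 5

Remark on the chemistry: the C15 configuration of the target (3,4-trans in the lactone, all ring substituents equatorial) is taken to be the thermodynamically preferred one, so it can be corrected by base equilibration. The L-fructose-derived enantiomer of the Shi ketone and (2R)-but-3-yn-2-ol are taken as purchasable.

**Route**

Step 1
Reactants: 1 geranyl bromide; 2 (2R)-but-3-yn-2-ol
Product: 3 (2R,6E)-7,11-dimethyldodeca-6,10-dien-3-yn-2-ol
Conditions: CuI (20 mol %), NaI (20 mol %), K2CO3, DMF, 23 °C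
Reagents that add atoms: none
Why: Copper-acetylide alkylation of an allylic bromide should join the fragments at the primary carbon with retention of the E alkene and without touching the carbinol stereocentre.

Step 2
Reactants: 3 (2R,6E)-7,11-dimethyldodeca-6,10-dien-3-yn-2-ol
Product: 4 (2R,3E,6E)-7,11-dimethyldodeca-3,6,10-trien-2-ol
Conditions: NaAlH2(OCH2CH2OCH3)2, THF, 0 → 23 °C; aq. Rochelle salt
Reagents that add atoms: none
Why: Hydroxyl-directed trans-hydroalumination of the propargylic alcohol should give only the E allylic alcohol and leave the isolated alkenes and the stereocentre untouched.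

Step 3
Reactants: 4 (2R,3E,6E)-7,11-dimethyldodeca-3,6,10-trien-2-ol; 5 propanoic anhydride
Product: 6 (2R,3E,6E)-7,11-dimethyldodeca-3,6,10-trien-2-yl propanoate
Conditions: Et3N, DMAP (cat.), CH2Cl2, 0 → 23 °C
Reagents that add atoms: none
Why: DMAP-catalysed acylation of the secondary alcohol installs the propanoate that carries C15, C16, C17 and the future lactone oxygen.

Step 4
Reactants: 6 (2R,3E,6E)-7,11-dimethyldodeca-3,6,10-trien-2-yl propanoate
Product: 7 (2R,3E)-5-[(2S,3S)-3-{2-[(2S)-3,3-dimethyloxiran-2-yl]ethyl}-3-methyloxiran-2-yl]pent-3-en-2-yl propanoate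
Conditions: L-fructose-derived Shi ketone (0.6 equiv), KHSO5 (Oxone), K2CO3, Bu4NHSO4 (cat.), aq. Na2B4O7 buffer, MeCN/CH2(OMe)2, 0 °C
Reagents that add atoms: potassium peroxymonosulfate KHSO5, [K+].[O-]S(=O)(=O)OO
Why: Shi asymmetric epoxidation (chiral dioxirane, spiro transition state) should oxidise the two electron-rich trisubstituted alkenes and spare the disubstituted alkene deactivated by the allylic ester; the L-fructose-derived ketone sets (S,S) at the internal oxirane (future C3 and C4) and (S) at the terminal oxirane, which only masks C7.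

Step 5
Reactants: 7 (2R,3E)-5-[(2S,3S)-3-{2-[(2S)-3,3-dimethyloxiran-2-yl]ethyl}-3-methyloxiran-2-yl]pent-3-en-2-yl propanoate
Product: 11 (3S,4S,6R)-6-{(2S)-4-[(2S)-3,3-dimethyloxiran-2-yl]-2-hydroxybutan-2-yl}-3-methyl-4-[(1E)-prop-1-en-1-yl]oxan-2-one, via silyl ketene acetal 8 (not isolated), via silyl ester 9 (not isolated), via ammonium carboxylate 10 (not isolated)
Conditions: LiN(iPr)2, THF, −78 °C; Me3SiCl/Et3N, −78 → 23 °C; then Bu4NF, 45 °C; aq. NH4Cl
Reagents that add atoms: none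
Why: Kinetic deprotonation with LiN(iPr)2 in THF and O-silylation give the (E)-silyl ketene acetal 8 (methyl cis to the allylic oxygen), which undergoes the Ireland–Claisen [3,3]-sigmatropic rearrangement through a chair transition state to silyl ester 9 and so forms C15–C1; fluoride then frees carboxylate 10, whose oxygen opens the internal oxirane at C3 with inversion and forms O–C3. The closest known reaction types are the Ireland–Claisen rearrangement of (E)-allylic propanoates and the lactonisation of epoxy carboxylates by intramolecular SN2 opening. The oxan-2-one ring closes in the 6-exo-tet mode. C1 is set by 1,3-chirality transfer from the (R)-carbinol (its methyl equatorial in the chair, which also gives the E-propenyl group), C15 by the E geometry of the ketene acetal (anti to C1), C3 by inversion of the (3S)-oxirane carbon, and C4 is carried over from the oxirane with retention. The step needs attack at C3 and not at C4 or at the distal oxirane, which the lower substitution of C3 and the six-membered transition state secure; any C15 epimer from residual Z ketene acetal should converge to the wanted 3,4-trans lactone on brief exposure to DBU.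

Step 6
Reactants: 11 (3S,4S,6R)-6-{(2S)-4-[(2S)-3,3-dimethyloxiran-2-yl]-2-hydroxybutan-2-yl}-3-methyl-4-[(1E)-prop-1-en-1-yl]oxan-2-one
Product: 12 (3S,4S,6R)-6-{(2S)-4-[(2S)-3,3-dimethyloxiran-2-yl]-2-[(triethylsilyl)oxy]butan-2-yl}-3-methyl-4-[(1E)-prop-1-en-1-yl]oxan-2-one
Conditions: Et3SiOTf, 2,6-lutidine, CH2Cl2, −78 °C
Reagents that add atoms: triethylsilyl trifluoromethanesulfonate, CC[Si](CC)(CC)OS(=O)(=O)C(F)(F)F
Why: Silyl triflate silylation of the tertiary alcohol at low temperature with a hindered base should outpace Lewis-acid opening of the oxirane, and the ether blocks later cyclisation of the C4 oxygen onto C7 (tetrahydrofuran or lactol formation).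

Step 7
Reactants: 12 (3S,4S,6R)-6-{(2S)-4-[(2S)-3,3-dimethyloxiran-2-yl]-2-[(triethylsilyl)oxy]butan-2-yl}-3-methyl-4-[(1E)-prop-1-en-1-yl]oxan-2-one
Product: 13 (3S,4S,6R)-6-{(2S)-4-[(2S)-3,3-dimethyloxiran-2-yl]-2-[(triethylsilyl)oxy]butan-2-yl}-4-ethenyl-3-methyloxan-2-one
Conditions: second-generation Grubbs catalyst RuCl2(=CHPh)(PCy3)(H2IMes) (5 mol %), ethene (3 bar), CH2Cl2, 40 °C
Reagents that add atoms: ethene, C=C
Why: Cross-metathesis with ethene (ethenolysis) should trim the propenyl group, the only alkene in 12, to the vinyl group and so remove the carbon that served for chirality transfer.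

Step 8
Reactants: 14 pent-3-yn-1-ol
Product: 16 (3E)-4-iodopent-3-en-1-ol, via alkenylzirconocene 15 (not isolated)
Conditions: Cp2Zr(H)Cl (3 equiv), THF, 23 → 45 °C; then I2, 0 °C
Reagents that add atoms: iodine, [I][I]
Why: Hydrozirconation of the 2-alkyne with excess Schwartz reagent equilibrates zirconium to the less hindered methyl-bearing carbon, and syn addition followed by iodinolysis with retention fixes the E geometry.

Step 9
Reactants: 16 (3E)-4-iodopent-3-en-1-ol
Product: 17 (2E)-2,5-diiodopent-2-ene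
Conditions: I2, PPh3, imidazole, CH2Cl2, 0 °C
Reagents that add atoms: iodine, [I][I]
Why: Appel-type iodination converts the primary alcohol to the iodide under neutral conditions that leave the alkenyl iodide intact.

Step 10
Reactants: 17 (2E)-2,5-diiodopent-2-ene
Product: 18 (5E)-6-iodohept-5-en-1-yne
Conditions: LiC≡CH·H2NCH2CH2NH2, DMSO, 15 → 23 °C
Reagents that add atoms: lithium acetylide (ethane-1,2-diamine complex), [Li]C#C
Why: SN2 alkylation of lithium acetylide by the primary iodide adds C8 and C19, while the alkenyl iodide, whose vinylic hydrogen is syn to iodine, should resist elimination.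

Step 11
Reactants: 18 (5E)-6-iodohept-5-en-1-yne
Product: 20 (5E)-2-bromo-6-iodohepta-1,5-diene, via alkenylborane 19 (not isolated)
Conditions: B-bromo-9-BBN, CH2Cl2, 0 °C; then AcOH, 23 °C
Reagents that add atoms: 9-bromo-9-borabicyclo[3.3.1]nonane, BrB1C2CCCC1CCC2
Why: Syn bromoboration of the terminal alkyne followed by protonolysis of the C–B bond gives the 2-bromo-1-alkene regioselectively and leaves the alkenyl iodide untouched.

Step 12
Reactants: 13 (3S,4S,6R)-6-{(2S)-4-[(2S)-3,3-dimethyloxiran-2-yl]-2-[(triethylsilyl)oxy]butan-2-yl}-4-ethenyl-3-methyloxan-2-one; 20 (5E)-2-bromo-6-iodohepta-1,5-diene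
Product: 22 (3S,4R,6R)-4-[(3E)-7-bromo-3-methylocta-3,7-dien-1-yl]-6-{(2S)-4-[(2S)-3,3-dimethyloxiran-2-yl]-2-[(triethylsilyl)oxy]butan-2-yl}-3-methyloxan-2-one, via alkylborane 21 (not isolated)
Conditions: 9-BBN dimer, THF, 23 °C; then 20, Pd(dppf)Cl2 (5 mol %), AsPh3, Cs2CO3, DMF/H2O, 23 °C
Reagents that add atoms: none
Why: Anti-Markovnikov hydroboration of the only alkene of 13 and B-alkyl Suzuki–Miyaura coupling form C12–C13 with retention of the E geometry, the palladium catalyst inserting into the C–I bond much faster than into the C–Br bond.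

Step 13
Reactants: 22 (3S,4R,6R)-4-[(3E)-7-bromo-3-methylocta-3,7-dien-1-yl]-6-{(2S)-4-[(2S)-3,3-dimethyloxiran-2-yl]-2-[(triethylsilyl)oxy]butan-2-yl}-3-methyloxan-2-one
Product: 23 (3S,4R,6R)-4-[(3E)-7-bromo-3-methylocta-3,7-dien-1-yl]-3-methyl-6-{(2S)-5-oxo-2-[(triethylsilyl)oxy]pentan-2-yl}oxan-2-one
Conditions: H5IO6, THF/Et2O, 0 °C
Reagents that add atoms: none
Why: Periodic acid hydrolyses the terminal oxirane and cleaves the resulting glycol (Malaprade-type cleavage) to unveil the C7 aldehyde, while the trisubstituted alkene, the alkenyl bromide and the hindered tertiary silyl ether should survive.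

Step 14
Reactants: 23 (3S,4R,6R)-4-[(3E)-7-bromo-3-methylocta-3,7-dien-1-yl]-3-methyl-6-{(2S)-5-oxo-2-[(triethylsilyl)oxy]pentan-2-yl}oxan-2-one
Product: 24 (1R,3R,4S,7R,11E,15S)-7-hydroxy-4-[(triethylsilyl)oxy]cembra-8(19),11-dien-16,3-olide
Conditions: CrCl2 (6 equiv), NiCl2 (2 mol %), (S)-N-[2-(4-isopropyl-4,5-dihydro-1,3-oxazol-2-yl)-6-methylphenyl]methanesulfonamide, Et3N, MeCN/THF, 23 °C, 2 mM (slow addition)
Reagents that add atoms: none
Why: Nozaki–Hiyama–Kishi reaction: nickel-catalysed formation of the alkenylchromium species from the 2-bromo-1-alkene and its intramolecular addition to the aldehyde under high dilution should close the 14-membered ring and create the 2-methylene allylic alcohol; the chiral chromium sulfonamide complex is to direct attack to the Si face of the aldehyde, which gives (7R), and the enantiomeric ligand is taken if a model coupling shows the opposite sense.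

Step 15
Reactants: 24 (1R,3R,4S,7R,11E,15S)-7-hydroxy-4-[(triethylsilyl)oxy]cembra-8(19),11-dien-16,3-olide
Product: 25 (1R,3R,4S,7R,11S,12S,15S)-11,12-epoxy-7-hydroxy-4-[(triethylsilyl)oxy]cembr-8(19)-en-16,3-olide
Conditions: L-fructose-derived Shi ketone (0.4 equiv), KHSO5 (Oxone), K2CO3, Bu4NHSO4 (cat.), aq. Na2B4O7 buffer, MeCN/CH2(OMe)2, 0 °C
Reagents that add atoms: potassium peroxymonosulfate KHSO5, [K+].[O-]S(=O)(=O)OO
Why: Shi asymmetric epoxidation: the electron-rich E trisubstituted C11=C12 alkene should react in preference to the 1,1-disubstituted C8=C19 alkene, and the L-fructose-derived ketone delivers oxygen in the same sense as in step 4 to give (11S,12S).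

Step 16
Reactants: 25 (1R,3R,4S,7R,11S,12S,15S)-11,12-epoxy-7-hydroxy-4-[(triethylsilyl)oxy]cembr-8(19)-en-16,3-olide
Product: 26 (1R,3R,4S,7R,11S,12S,15S)-11,12-epoxy-4,7-dihydroxycembr-8(19)-en-16,3-olide (target)
Conditions: Bu4NF, AcOH, THF, 0 → 23 °C
Reagents that add atoms: none
Why: Fluoride-mediated cleavage of the tertiary silyl ether, buffered with acetic acid so that neither the lactone nor the oxirane is opened, releases the C4 hydroxyl and gives the target.

**Compound list**

1 | geranyl bromide, (2E)-1-bromo-3,7-dimethylocta-2,6-diene | CC(C)=CCC/C(C)=C/CBr | starting material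
2 | (2R)-but-3-yn-2-ol | C[C@@H](O)C#C | starting material
3 | (2R,6E)-7,11-dimethyldodeca-6,10-dien-3-yn-2-ol | C[C@@H](O)C#CC/C=C(\C)CCC=C(C)C | intermediate
4 | (2R,3E,6E)-7,11-dimethyldodeca-3,6,10-trien-2-ol | C[C@@H](O)/C=C/C/C=C(\C)CCC=C(C)C | intermediate
5 | propanoic anhydride | CCC(=O)OC(=O)CC | starting material
6 | (2R,3E,6E)-7,11-dimethyldodeca-3,6,10-trien-2-yl propanoate | C[C@@H](OC(=O)CC)/C=C/C/C=C(\C)CCC=C(C)C | intermediate
7 | (2R,3E)-5-[(2S,3S)-3-{2-[(2S)-3,3-dimethyloxiran-2-yl]ethyl}-3-methyloxiran-2-yl]pent-3-en-2-yl propanoate | C[C@@H](OC(=O)CC)/C=C/C[C@@H]1O[C@@]1(C)CC[C@@H]2OC2(C)C | intermediate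
8 | (E)-O-trimethylsilyl ketene acetal of 7 (methyl trans to OSi) | C/C=C(/O[Si](C)(C)C)O[C@H](C)/C=C/C[C@@H]1O[C@@]1(C)CC[C@@H]2OC2(C)C | intermediate
9 | trimethylsilyl (2S,3S,4E)-3-{[(2S,3S)-3-{2-[(2S)-3,3-dimethyloxiran-2-yl]ethyl}-3-methyloxiran-2-yl]methyl}-2-methylhex-4-enoate | C[Si](C)(C)OC(=O)[C@@H](C)[C@H](/C=C/C)C[C@@H]1O[C@@]1(C)CC[C@@H]2OC2(C)C | intermediate
10 | tetrabutylammonium (2S,3S,4E)-3-{[(2S,3S)-3-{2-[(2S)-3,3-dimethyloxiran-2-yl]ethyl}-3-methyloxiran-2-yl]methyl}-2-methylhex-4-enoate | CCCC[N+](CCCC)(CCCC)CCCC.[O-]C(=O)[C@@H](C)[C@H](/C=C/C)C[C@@H]1O[C@@]1(C)CC[C@@H]2OC2(C)C | intermediate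
11 | (3S,4S,6R)-6-{(2S)-4-[(2S)-3,3-dimethyloxiran-2-yl]-2-hydroxybutan-2-yl}-3-methyl-4-[(1E)-prop-1-en-1-yl]oxan-2-one | C/C=C/[C@@H]1C[C@@H](OC(=O)[C@H]1C)[C@@](C)(O)CC[C@@H]2OC2(C)C | intermediate
12 | (3S,4S,6R)-6-{(2S)-4-[(2S)-3,3-dimethyloxiran-2-yl]-2-[(triethylsilyl)oxy]butan-2-yl}-3-methyl-4-[(1E)-prop-1-en-1-yl]oxan-2-one | C/C=C/[C@@H]1C[C@@H](OC(=O)[C@H]1C)[C@@](C)(O[Si](CC)(CC)CC)CC[C@@H]2OC2(C)C | intermediate
13 | (3S,4S,6R)-6-{(2S)-4-[(2S)-3,3-dimethyloxiran-2-yl]-2-[(triethylsilyl)oxy]butan-2-yl}-4-ethenyl-3-methyloxan-2-one | C=C[C@@H]1C[C@@H](OC(=O)[C@H]1C)[C@@](C)(O[Si](CC)(CC)CC)CC[C@@H]2OC2(C)C | intermediate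
14 | pent-3-yn-1-ol | CC#CCCO | starting material
15 | (E)-alkenylzirconocene chloride from 14 (zirconium on the methyl-bearing carbon, oxygen zirconated) | C/C(=C\CCO[Zr](Cl)(C1C=CC=C1)C1C=CC=C1)[Zr](Cl)(C1C=CC=C1)C1C=CC=C1 | intermediate
16 | (3E)-4-iodopent-3-en-1-ol | OCC/C=C(\C)I | intermediate
17 | (2E)-2,5-diiodopent-2-ene | ICC/C=C(\C)I | intermediate
18 | (5E)-6-iodohept-5-en-1-yne | C#CCC/C=C(\C)I | intermediate
19 | 9-[(1Z,5E)-2-bromo-6-iodohepta-1,5-dien-1-yl]-9-borabicyclo[3.3.1]nonane | Br/C(CC/C=C(\C)I)=C\B1C2CCCC1CCC2 | intermediate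
20 | (5E)-2-bromo-6-iodohepta-1,5-diene | C=C(Br)CC/C=C(\C)I | intermediate
21 | 9-{2-[(3S,4R,6R)-6-{(2S)-4-[(2S)-3,3-dimethyloxiran-2-yl]-2-[(triethylsilyl)oxy]butan-2-yl}-3-methyl-2-oxooxan-4-yl]ethyl}-9-borabicyclo[3.3.1]nonane | B1(CC[C@@H]3C[C@@H](OC(=O)[C@H]3C)[C@@](C)(O[Si](CC)(CC)CC)CC[C@@H]4OC4(C)C)C2CCCC1CCC2 | intermediate
22 | (3S,4R,6R)-4-[(3E)-7-bromo-3-methylocta-3,7-dien-1-yl]-6-{(2S)-4-[(2S)-3,3-dimethyloxiran-2-yl]-2-[(triethylsilyl)oxy]butan-2-yl}-3-methyloxan-2-one | C=C(Br)CC/C=C(\C)CC[C@@H]1C[C@@H](OC(=O)[C@H]1C)[C@@](C)(O[Si](CC)(CC)CC)CC[C@@H]2OC2(C)C | intermediate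
23 | (3S,4R,6R)-4-[(3E)-7-bromo-3-methylocta-3,7-dien-1-yl]-3-methyl-6-{(2S)-5-oxo-2-[(triethylsilyl)oxy]pentan-2-yl}oxan-2-one | C=C(Br)CC/C=C(\C)CC[C@@H]1C[C@@H](OC(=O)[C@H]1C)[C@@](C)(O[Si](CC)(CC)CC)CCC=O | intermediate
24 | (1R,3R,4S,7R,11E,15S)-7-hydroxy-4-[(triethylsilyl)oxy]cembra-8(19),11-dien-16,3-olide | C=C1CC/C=C(\C)CC[C@@H]2C[C@@H](OC(=O)[C@H]2C)[C@@](C)(O[Si](CC)(CC)CC)CC[C@H]1O | intermediate
25 | (1R,3R,4S,7R,11S,12S,15S)-11,12-epoxy-7-hydroxy-4-[(triethylsilyl)oxy]cembr-8(19)-en-16,3-olide | C=C1CC[C@@H]2O[C@@]2(C)CC[C@@H]3C[C@@H](OC(=O)[C@H]3C)[C@@](C)(O[Si](CC)(CC)CC)CC[C@H]1O | intermediate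
26 | (1R,3R,4S,7R,11S,12S,15S)-11,12-epoxy-4,7-dihydroxycembr-8(19)-en-16,3-olide | C=C1CC[C@@H]2O[C@@]2(C)CC[C@@H]2C[C@@H](OC(=O)[C@H]2C)[C@@](C)(O)CC[C@H]1O | target

**Step count and risks**

Total step count: 16. Longest linear sequence: 12 steps (steps 1–7 and 12–16); the side branch to 20 has 4 steps (steps 8–11).

The three steps most likely to fail:

Step 5 (key step). What may go wrong: opening of either oxirane by chloride or by the silylating agent during enolisation and rearrangement, cyclisation of the freed C4 alkoxide onto the terminal oxirane, or erosion of the chirality transfer through a boat transition state. The fallback sets out from 6 and comes back at 13; it moves the epoxidation behind the rearrangement so that no oxirane is present when the carbon–carbon bond is made. Ireland–Claisen rearrangement of the epoxide-free ester 6 (LiN(iPr)2, Me3SiCl/Et3N, THF, −78 → 23 °C; dilute acid) should give (2S,3S,4E)-3-[(2E)-3,7-dimethylocta-2,6-dien-1-yl]-2-methylhex-4-enoic acid F1. Ethenolysis with the first-generation Grubbs catalyst RuCl2(=CHPh)(PCy3)2, which should leave the trisubstituted alkenes alone, would give (2S,3S,5E)-3-ethenyl-2,6,10-trimethylundeca-5,9-dienoic acid F2. Shi epoxidation of its two trisubstituted alkenes with the L-fructose-derived ketone (the vinyl group is inert), followed by buffering to about pH 5, should close the lactone to (3S,4S,6R)-6-{(2S)-4-[(2S)-3,3-dimethyloxiran-2-yl]-2-hydroxybutan-2-yl}-4-ethenyl-3-methyloxan-2-one F3. Silylation (Et3SiOTf, 2,6-lutidine, −78 °C) then returns to 13.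

Step 14. What may go wrong: oligomerisation in place of ring closure, slow insertion into the C–Br bond, or poor facial selectivity at the aldehyde. The fallback sets out from 23 and comes back at 24; it gives up control of C7 in the bond-forming step and sets it by reagent-controlled reduction. Ring closure of 23 with CrCl2/NiCl2 in DMSO without ligand would give 24 together with its C7 epimer, (1R,3R,4S,7S,11E,15S)-7-hydroxy-4-[(triethylsilyl)oxy]cembra-8(19),11-dien-16,3-olide F4. Oxidation of the mixture with Dess–Martin periodinane should give the macrocyclic enone (1R,3R,4S,11E,15S)-7-oxo-4-[(triethylsilyl)oxy]cembra-8(19),11-dien-16,3-olide F5. Corey–Bakshi–Shibata reduction with the (S)-2-methyl oxazaborolidine and catecholborane at −78 °C (the alkenyl group acting as the large substituent) should deliver the (7R) alcohol 24.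

Step 15. What may go wrong: poor facial selectivity, because the conformation of the macrocycle may override the catalyst, or competing oxidation of the exocyclic alkene. The fallback sets out from 23 and comes back at 25; it places the epoxidation on the open chain, where catalyst control is most reliable. Acetalisation of 23 (MeOH, PPTS) should give (3S,4R,6R)-4-[(3E)-7-bromo-3-methylocta-3,7-dien-1-yl]-6-{(2S)-5,5-dimethoxy-2-[(triethylsilyl)oxy]pentan-2-yl}-3-methyloxan-2-one F6. Shi epoxidation with the L-fructose-derived ketone would give (3S,4R,6R)-4-{2-[(2S,3S)-3-(3-bromobut-3-en-1-yl)-2-methyloxiran-2-yl]ethyl}-6-{(2S)-5,5-dimethoxy-2-[(triethylsilyl)oxy]pentan-2-yl}-3-methyloxan-2-one F7. Mild acetal hydrolysis (PPTS, wet acetone) would give (3S,4R,6R)-4-{2-[(2S,3S)-3-(3-bromobut-3-en-1-yl)-2-methyloxiran-2-yl]ethyl}-3-methyl-6-{(2S)-5-oxo-2-[(triethylsilyl)oxy]pentan-2-yl}oxan-2-one F8. Ring closure of F8 under the conditions of step 14 then gives 25 directly.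

Further compounds
F1 | step 5 | (2S,3S,4E)-3-[(2E)-3,7-dimethylocta-2,6-dien-1-yl]-2-methylhex-4-enoic acid | OC(=O)[C@@H](C)[C@H](/C=C/C)C/C=C(\C)CCC=C(C)C
F2 | step 5 | (2S,3S,5E)-3-ethenyl-2,6,10-trimethylundeca-5,9-dienoic acid | OC(=O)[C@@H](C)[C@H](C=C)C/C=C(\C)CCC=C(C)C
F3 | step 5 | (3S,4S,6R)-6-{(2S)-4-[(2S)-3,3-dimethyloxiran-2-yl]-2-hydroxybutan-2-yl}-4-ethenyl-3-methyloxan-2-one | C=C[C@@H]1C[C@@H](OC(=O)[C@H]1C)[C@@](C)(O)CC[C@@H]2OC2(C)C
F4 | step 14 | (1R,3R,4S,7S,11E,15S)-7-hydroxy-4-[(triethylsilyl)oxy]cembra-8(19),11-dien-16,3-olide | C=C1CC/C=C(\C)CC[C@@H]2C[C@@H](OC(=O)[C@H]2C)[C@@](C)(O[Si](CC)(CC)CC)CC[C@@H]1O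
F5 | step 14 | (1R,3R,4S,11E,15S)-7-oxo-4-[(triethylsilyl)oxy]cembra-8(19),11-dien-16,3-olide | C=C1CC/C=C(\C)CC[C@@H]2C[C@@H](OC(=O)[C@H]2C)[C@@](C)(O[Si](CC)(CC)CC)CCC1=O
F6 | step 15 | (3S,4R,6R)-4-[(3E)-7-bromo-3-methylocta-3,7-dien-1-yl]-6-{(2S)-5,5-dimethoxy-2-[(triethylsilyl)oxy]pentan-2-yl}-3-methyloxan-2-one | C=C(Br)CC/C=C(\C)CC[C@@H]1C[C@@H](OC(=O)[C@H]1C)[C@@](C)(O[Si](CC)(CC)CC)CCC(OC)OC
F7 | step 15 | (3S,4R,6R)-4-{2-[(2S,3S)-3-(3-bromobut-3-en-1-yl)-2-methyloxiran-2-yl]ethyl}-6-{(2S)-5,5-dimethoxy-2-[(triethylsilyl)oxy]pentan-2-yl}-3-methyloxan-2-one | C=C(Br)CC[C@@H]2O[C@@]2(C)CC[C@@H]1C[C@@H](OC(=O)[C@H]1C)[C@@](C)(O[Si](CC)(CC)CC)CCC(OC)OC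
F8 | step 15 | (3S,4R,6R)-4-{2-[(2S,3S)-3-(3-bromobut-3-en-1-yl)-2-methyloxiran-2-yl]ethyl}-3-methyl-6-{(2S)-5-oxo-2-[(triethylsilyl)oxy]pentan-2-yl}oxan-2-one | C=C(Br)CC[C@@H]2O[C@@]2(C)CC[C@@H]1C[C@@H](OC(=O)[C@H]1C)[C@@](C)(O[Si](CC)(CC)CC)CCC=O
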